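The readings are simulated from invented constants.

A small charge of substrate under a large charge of coupling partner is where I start, and zeta is such a flask.

| flask | substrate | fresh partner | coupling partner | temperature | remark | time |
|---|---|---|---|---|---|---|
| cedar | 0.088 M | 0.33 M | 0.39 M | 85 °C | run made earlier |  |
| maple | 0.29 M | 0.33 M | 0.39 M | 110 °C | run made earlier |  |
| birch | 1 M | 0.33 M | 0.39 M | 85 °C | run made earlier |  |
| oak | 0.30 M | 0.32 M | 0.39 M | 110 °C | run made earlier |  |
| zeta | 0.080 M | 0.330 M | 0.390 M | 130 °C |  | 1.0 h |
| epsilon | 0.30 M | 0.330 M | 0.390 M | 90 °C |  | 1.0 h |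
| theta | 0.30 M | 0.330 M | 0.390 M | 105 °C |  | 1.0 h |
| beta | 0.30 M | 0.200 M | 0.390 M | 110 °C |  | 1.0 h |
| alpha | 1.2 M | 0.330 M | 0.390 M | 90 °C |  | 1.0 h |

- cedar (time / min: open intermediate / %, target / %): 2.50: 17.0, 0; 5.00: 30.0, 0; 8.00: 39.2, 0.8; 15.0: 52.2, 1.7; 30.0: 61.2, 7.2
- maple (time / min: open intermediate / %, target / %): 1.00: 30.8, 0; 3.00: 52.9, 1.1; 6.00: 63.2, 5.2; 8.00: 61.4, 9.7; 12.0: 57.0, 11.9
- birch (time / min: open intermediate / %, target / %): 6.00: 23.6, 0; 12.0: 30.6, 0.3; 20.0: 31.8, 0.8; 25.0: 32.9, 1.5; 30.0: 30.6, 0.7
- oak (time / min: open intermediate / %, target / %): 1.00: 31.3, 0; 3.00: 51.8, 2.4; 6.00: 62.1, 8.0; 8.00: 60.7, 7.7; 12.0: 57.5, 9.4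

(standard deviation of a reading: 1 percentage point)



1. the flasks by amount of open intermediate, in percent of the substrate charged, highest first, at 1.0 h (zeta / epsilon / theta / beta / alpha)
2. the same order at 6.0 min (zeta / epsilon / theta / beta / alpha)
3. the amount of open intermediate, in percent of the substrate charged of the flask you put first, at 1.0 h
4. the amount of open intermediate, in percent of the substrate charged of the flask you put last, at 1.0 h

The charge of coupling partner over the charge of substrate is 4.88 in zeta. I call this ratio the coupling budget, counted in shares of the substrate charge. Cedar looks nearly the same, with a budget of 4.43, but it runs at 85 °C against 130 °C for zeta.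

Birch runs at the temperature of cedar with a budget of 0.390. Its open intermediate stalls near 32.9%, lower than that budget. Its target reads 0.7% at 30.0 min, while cedar's has climbed to 7.2%. The stall also lies close to birch's share of fresh partner, so these readings do not separate the partners. I bet on the coupling partner as the limiting reagent, and I read birch as saying that the step to target needs it too. So a substrate costs one share to open and a second to finish. With the substrate fully taken up and all of the coupling partner going to those two costs, the open intermediate stranded is two shares minus the budget.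

Cedar and zeta both have budgets above two, so the rule strands nothing in either. Cedar's open intermediate reads 52.2% at 15.0 min and 61.2% at 30.0 min, whereas the readings of maple at 110 °C are highest at 6.00 min. Zeta is hotter than maple and runs for 1.0 h, so I put it last, near zero. Epsilon, theta and beta have a budget of 1.30, so full uptake there strands 70.0%.

The forecast gives epsilon > theta > alpha > beta > zeta at 1.0 h and zeta > theta > beta > epsilon > alpha at 6.0 min, with epsilon at 53% and zeta at 6%. Of birch's small target it says “High substrate seems to suppress this”. I differ there, since I take the step to target to wait on coupling partner.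

The flasks stand beta > epsilon > theta > alpha > zeta at 1.0 h and beta > theta > epsilon > alpha > zeta at 6.0 min, with the open intermediate of beta at 59.9% and of zeta at 0% at 1.0 h.

    substrate + coupling partner → open intermediate (k = 0.340 M⁻¹ min⁻¹, Ea = 81.0 kJ mol⁻¹)
    coupling partner + fresh partner → second intermediate (k = 0.0760 M⁻¹ min⁻¹, Ea = 76.0 kJ mol⁻¹)
    open intermediate + second intermediate → target (k = 0.130 M⁻¹ min⁻¹, Ea = 91.0 kJ mol⁻¹)
    target ⇌ isomer of the product (K = 5.00, k = 0.0500 min⁻¹, Ea = 95.0 kJ mol⁻¹, ΔH = −34.0 kJ mol⁻¹)
    substrate ⇌ dormant form (K = 0.530, k = 0.120 min⁻¹, Ea = 102 kJ mol⁻¹, ΔH = −38.0 kJ mol⁻¹)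
    (constants at 90 °C)

In zeta at 1.00 h the substrate stands at 0%, and the charge sits as isomer of the product, 62.1%, and target, 37.9%. By the rule zeta's budget of 4.88 strands nothing. Its neighbour with 0.20 M of substrate has a budget of 1.95, so the rule strands 5.00% at full uptake, and that flask holds 4.47% of open intermediate.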